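Time at 60 °C stops adding J early: from 2.00 h on, the gamma run stays between 48% and 50% of the D charged, and the delta run stops near 33%.

| flask | D | X | temperature | remark | time |
|---|---|---|---|---|---|
| gamma | 0.065 M | 0.195 M | 60 °C | run made earlier |  |
| delta | 0.065 M | 0.098 M | 60 °C | run made earlier |  |
| Sunday's | 0.065 M | 0.195 M (fed, over 8.0 h) | 60 °C | all else is in the flask from the start; the feed brings no volume worth counting | 10 h |
| Monday's | 0.065 M (in portions, 2, over 8.0 h) | 0.195 M | 60 °C | first portion at the start, last at 8.0 h | 10 h |
| Friday's | 0.065 M | 0.195 M (fed, over 8.0 h) |  | the addition at 20 °C, then warmed to 60 °C; the feed brings no volume worth counting | 10 h |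
| Wednesday's | 0.065 M | 0.195 M (fed, over 50 min) | 60 °C | all else is in the flask from the start; the feed brings no volume worth counting | 10 h |
| Thursday's | 0.065 M (fed, over 8.0 h) | 0.195 M | 60 °C | all else is in the flask from the start; the feed brings no volume worth counting | 10 h |
| Saturday's | 0.065 M | 0.195 M |  | everything together at the start at 20 °C, warmed to 60 °C at 8.0 h | 10 h |

| gamma: time / h | gamma: J / % | delta: time / h | delta: J / % |
|---|---|---|---|
| 0.500 | 30 | 0.250 | 16 |
| 0.833 | 44 | 0.417 | 20 |
| 1.33 | 46 | 0.667 | 27 |
| 2.00 | 48 | 1.00 | 32 |
| 4.00 | 50 | 2.00 | 33 |
| 6.00 | 48 | 3.00 | 31 |

(readings scatter by 1.5 percentage points)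

* which flask leads in amount of J, in percent of the D charged ("all alike" within 1.5 percentage points) (Sunday's / Monday's / Friday's / Wednesday's / Thursday's / Saturday's / all alike)
* how much J is there at the end, in percent of the D charged: Sunday's
* how much J is there at the end, in percent of the D charged: Monday's
* how much J is there at the end, in percent of the D charged: Friday's
* how much J is there at the end, in percent of the D charged: Wednesday's
* how much J is there at the end, in percent of the D charged: Thursday's
* how much J is there at the end, in percent of the D charged: Saturday's

- the earlier runs do not show what temperature does; that part of a forecast is a guess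

Taking one X per D, J at the gamma plateau has used 0.0325 M of X, less than the 0.195 M charged, so the X taken into J does not account for the stop. This reckoning therefore supposes that X decays by itself in first-order fashion, a choice the two runs do not prove. Between delta and gamma, the plateau readings give an order in X of 0.604, which this reckoning takes as 0.5. The rate of J then follows the square root of [X] and fades with a time constant of twice the life of X. The gamma reading at 0.500 h, set against the plateau, gives τ = 0.273 h, the mean life of X against its own loss. The same reading puts the starting rate of the gamma run at 0.916 /h of the D charged.

Sunday's feed lasts 8.0 h, far longer than τ, so X should settle where feed balances loss: the feed rate times τ, or 0.00665 M. The square-root rule turns that level into a rate of 0.169 /h, and over the feed this adds up to 135% of the charge, more than the D present. The weak link is clear: D was held full. Both runs charge the same D, so its order is unread. Guessing 0.5 again, the square root of [D] falls steadily, and J reaches an estimated 89.6% by the end of the feed, above the gamma plateau. This reckoning names Sunday's as leader.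

The forecast differs: it says all alike, with 5.5% for Sunday's, 48% for Monday's, 42% for Friday's, 26% for Wednesday's, 48% for Thursday's and 48% for Saturday's, on the reading that “D turns on its own into a short-lived intermediate”.

Sunday's ends with 94.8% of J and leads, above every other flask: Wednesday's ends with 58.5%, Friday's with 48.9%, Saturday's with 48.4%, Monday's with 34.0% and Thursday's with 10.4%.

    D + X → J, rate k1*[D]^0.5*[X]^0.5 (k = 0.0104 /min, Ea = 110 kJ/mol)
    X → Q (k = 0.0483 /min, Ea = 109 kJ/mol)
    (constants at 60 °C)

Sunday's mean [X] over the first 8.0 h is 0.00552 M, below the level of 0.00665 M reckoned from τ. On Wednesday's flask the same τ, with X fed over 50 min, gives a level of 0.0638 M; taken as held through the feed, that level gives a rate of 0.524 /h, and so an estimated 38.9% of J by the end of the feed. Wednesday's flask holds 37.4% of J at 0.833 h.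

The runs are simulated with constants of no real substance.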